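**Strategy.** The only ring of Hansfordiol B, the benzene ring, is not bought but built from an open chain. Its pattern (OH on C1 and C3, the 16-oxoheptadecyl chain on C5, H on C2, C4 and C6) is that of a folded polyketide, so the ring is cut at the C5–C6 bond. The precursor is a methyl 3,5,7-trioxo ester whose distal ketone is masked as a dioxolane. In one operation its C2 methylene adds to the C7 ketone, water is lost and the ring aromatizes to a 6-alkyl resorcylate. The ester carbon that steered the closure is then removed as carbon dioxide.

Key step: step 8

Remarks on the chemistry: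
- The 1,3-dicarbonyl compounds 10, 11, 13 and 14 are drawn as keto tautomers although they will exist largely as enols; 14 is a stereoisomer mixture whose stereocentres vanish on aromatization.
- The open-chain precursor 13 is a docosanoate carrying the dioxolane on C22; counting the ketal carbon and its methyl, the chain has 24 carbons.
- The Weinreb amide is made before the ketal, so the free acid never meets the glycol. Steps 7 and 8 are telescoped without purification. Ester hydrolysis, ketal hydrolysis and decarboxylation share one flask in step 9.

**Step 1**
Reactants: 1 16-bromohexadecanoic acid; 2 lithium acetylide–ethylenediamine complex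
Product: 3 octadec-17-ynoic acid
Conditions: LiC≡CH·H2NCH2CH2NH2 (3.5 equiv), DMSO, 10 °C → rt; then 1 M HCl
Reagents that add atoms: none
Why: SN2 alkylation of an acetylide anion: the first equivalent converts the acid into its lithium carboxylate, and in DMSO the remaining acetylide displaces the unhindered primary bromide, where substitution outruns elimination.

**Step 2**
Reactants: 3 octadec-17-ynoic acid
Product: 4 17-oxooctadecanoic acid
Conditions: (IPr)AuCl (2 mol %; IPr = 1,3-bis(2,6-diisopropylphenyl)imidazol-2-ylidene), AgSbF6 (2 mol %), 1,4-dioxane/H2O (2:1), 100 °C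
Reagents that add atoms: water, O
Why: Markovnikov hydration of a terminal alkyne under cationic monovalent gold catalysis: water adds to the internal carbon of the gold-bound alkyne and the enol tautomerizes, so only the methyl ketone can result, and the large excess of water outcompetes addition of the remote carboxylic acid.

**Step 3**
Reactants: 4 17-oxooctadecanoic acid
Product: 6 N-methoxy-N-methyl-17-oxooctadecanamide, via acyl imidazolide 5 (not isolated)
Conditions: CDI (1.2 equiv), THF, rt; then MeNH(OMe)·HCl (1.5 equiv), rt
Reagents that add atoms: N,O-dimethylhydroxylamine hydrochloride, CNOC.Cl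
Why: Amide coupling through an acyl imidazolide: CDI activates the acid with loss of CO2, the imidazole released frees the amine from its hydrochloride, and the ketone is inert to both reagents, so the Weinreb amide forms before any glycol is present that could esterify the acid.

**Step 4**
Reactants: 6 N-methoxy-N-methyl-17-oxooctadecanamide
Product: 7 N-methoxy-N-methyl-16-(2-methyl-1,3-dioxolan-2-yl)hexadecanamide
Conditions: HOCH2CH2OH (5 equiv), TsOH·H2O (5 mol %), toluene, reflux, Dean–Stark trap
Reagents that add atoms: ethylene glycol, OCCO
Why: Acid-catalysed ketalization driven by azeotropic removal of water turns the unhindered methyl ketone into the dioxolane, while the tertiary N-methoxy amide does not react with a diol under catalytic sulfonic acid.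

**Step 5**
Reactants: 8 2,2,6-trimethyl-4H-1,3-dioxin-4-one; 9 acetyl chloride
Product: 10 2,2-dimethyl-6-(2-oxopropyl)-4H-1,3-dioxin-4-one
Conditions: 8 (2.0 equiv), LiN(SiMe3)2 (2.0 equiv), THF, −78 °C; then 9 (1.0 equiv), −78 °C; cold 1 M HCl quench
Reagents that add atoms: none
Why: Claisen-type C-acylation of a vinylogous ester enolate: deprotonation of the 6-methyl group gives the lithium dienolate, which is acetylated at that carbon at −78 °C, and the second equivalent of dienolate takes up the proton of the more acidic product so that it is not acylated twice.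

**Step 6**
Reactants: 7 N-methoxy-N-methyl-16-(2-methyl-1,3-dioxolan-2-yl)hexadecanamide; 10 2,2-dimethyl-6-(2-oxopropyl)-4H-1,3-dioxin-4-one
Product: 11 2,2-dimethyl-6-[19-(2-methyl-1,3-dioxolan-2-yl)-2,4-dioxononadecyl]-4H-1,3-dioxin-4-one
Conditions: 10 (2.5 equiv), LiN(i-Pr)2 (5.0 equiv), THF, −78 → −40 °C; then 7 (1.0 equiv), −78 → −30 °C; sat. aq. NH4Cl
Reagents that add atoms: none
Why: Acylation of a β-dicarbonyl-type dianion by a Weinreb amide: the second deprotonation generates the more reactive terminal methyl enolate, which adds to the amide to give a chelated tetrahedral intermediate that cannot over-add and releases the 1,3-diketone only on quenching, while dioxolane and dioxinone are inert to the amide base at low temperature.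

**Step 7**
Reactants: 11 2,2-dimethyl-6-[19-(2-methyl-1,3-dioxolan-2-yl)-2,4-dioxononadecyl]-4H-1,3-dioxin-4-one
Product: 13 methyl 22-(2-methyl-1,3-dioxolan-2-yl)-3,5,7-trioxodocosanoate, via acylketene 12 (not isolated)
Conditions: toluene, MeOH (10 equiv), 110 °C (sealed tube); concentrate and use crude
Reagents that add atoms: methanol, CO
Why: Thermal retro-[4+2] fragmentation (retro-hetero-Diels–Alder) of the dioxinone expels acetone, and the acylketene so formed is trapped by the excess methanol faster than by its own enol oxygen, giving the β-keto ester under neutral conditions that leave the dioxolane untouched.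

**Step 8**
Reactants: 13 methyl 22-(2-methyl-1,3-dioxolan-2-yl)-3,5,7-trioxodocosanoate
Product: 15 methyl 2,4-dihydroxy-6-[15-(2-methyl-1,3-dioxolan-2-yl)pentadecyl]benzoate, via cyclic aldol 14 (not isolated)
Conditions: K2CO3 (2 equiv), MeOH, rt; then AcOH (excess), 40 °C
Reagents that add atoms: none
Why: Carbonate deprotonates the doubly activated C2 methylene (between the ester and the C3 ketone) and this enolate adds to the C7 ketone, forming the C2–C7 bond and the cyclic aldol 14; loss of the C7 hydroxyl with the C2 hydrogen and enolization of the C3 and C5 carbonyls, completed on acidification, then give the benzene ring. The closest known reaction type is the biomimetic aldol cyclization–aromatization of 3,5,7-triketo esters to 6-alkyl-2,4-dihydroxybenzoates, an intramolecular Knoevenagel-type aldol condensation. The one ring, the six-membered carbocycle C2–C3–C4–C5–C6–C7 that becomes the arene, is closed by a 6-exo-trig attack on the C7 carbonyl, favoured whether the delocalized enolate is counted as enolexo through C1 or enolendo through C3. The product has no stereocentre, and the two that appear in 14 (C2 and C7 of the chain) are erased by the dehydration, so nothing needs to control them. The selectivity needed is C2-to-C7 aldol closure over Claisen attack of C6 on the ester (acylphloroglucinol), lactonization of an enol oxygen onto the ester (pyrone) and aldol attack of C8 on the C3 ketone; it is secured because a ketone is a much better electrophile than a methyl ester under carbonate, because C8 is activated by one carbonyl only and is not deprotonated, and because the aldol addition to C7 is followed by an irreversible dehydration to the arene. The dioxolane keeps the distal ketone out of all enolate chemistry and is stable to carbonate and to buffered acetic acid.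

**Step 9**
Reactants: 15 methyl 2,4-dihydroxy-6-[15-(2-methyl-1,3-dioxolan-2-yl)pentadecyl]benzoate
Product: 18 Hansfordiol B (17-(3,5-dihydroxyphenyl)heptadecan-2-one), via resorcylic acid 16 (not isolated), via keto acid 17 (not isolated)
Conditions: KOH (10 equiv), MeOH/H2O (1:1), reflux, Ar; then 3 M HCl to pH 1, 1,4-dioxane, rt, then 70 °C
Reagents that add atoms: water, O
Why: Ester saponification (acyl substitution by hydroxide, run under argon) gives the carboxylate, and after acidification the dioxolane is hydrolysed and the 2,4-dihydroxybenzoic acid undergoes protodecarboxylation by ipso-protonation of the carbon that lies ortho and para to the two hydroxyl groups, a loss of CO2 that such β-resorcylic acids undergo on gentle warming.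

**Compound list**
1 | 16-bromohexadecanoic acid | OC(=O)CCCCCCCCCCCCCCCBr | starting material
2 | lithium acetylide–ethylenediamine complex | [Li]C#C.NCCN | starting material
3 | octadec-17-ynoic acid | C#CCCCCCCCCCCCCCCCC(=O)O | intermediate
4 | 17-oxooctadecanoic acid | CC(=O)CCCCCCCCCCCCCCCC(=O)O | intermediate
5 | 1-(1H-imidazol-1-yl)octadecane-1,17-dione (acyl imidazolide of 4) | CC(=O)CCCCCCCCCCCCCCCC(=O)n1ccnc1 | intermediate (not isolated)
6 | N-methoxy-N-methyl-17-oxooctadecanamide | CC(=O)CCCCCCCCCCCCCCCC(=O)N(C)OC | intermediate
7 | N-methoxy-N-methyl-16-(2-methyl-1,3-dioxolan-2-yl)hexadecanamide | CC1(OCCO1)CCCCCCCCCCCCCCCC(=O)N(C)OC | intermediate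
8 | 2,2,6-trimethyl-4H-1,3-dioxin-4-one | CC1=CC(=O)OC(C)(C)O1 | starting material
9 | acetyl chloride | CC(Cl)=O | starting material
10 | 2,2-dimethyl-6-(2-oxopropyl)-4H-1,3-dioxin-4-one | CC(=O)CC1=CC(=O)OC(C)(C)O1 | intermediate
11 | 2,2-dimethyl-6-[19-(2-methyl-1,3-dioxolan-2-yl)-2,4-dioxononadecyl]-4H-1,3-dioxin-4-one | CC1(OCCO1)CCCCCCCCCCCCCCCC(=O)CC(=O)CC2=CC(=O)OC(C)(C)O2 | intermediate
12 | 22-(2-methyl-1,3-dioxolan-2-yl)docos-1-ene-1,3,5,7-tetrone (acylketene) | O=C=CC(=O)CC(=O)CC(=O)CCCCCCCCCCCCCCCC1(C)OCCO1 | intermediate (not isolated)
13 | methyl 22-(2-methyl-1,3-dioxolan-2-yl)-3,5,7-trioxodocosanoate | COC(=O)CC(=O)CC(=O)CC(=O)CCCCCCCCCCCCCCCC1(C)OCCO1 | intermediate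
14 | methyl 2-hydroxy-2-[15-(2-methyl-1,3-dioxolan-2-yl)pentadecyl]-4,6-dioxocyclohexane-1-carboxylate (stereoisomer mixture) | COC(=O)C1C(=O)CC(=O)CC1(O)CCCCCCCCCCCCCCCC2(C)OCCO2 | intermediate (not isolated)
15 | methyl 2,4-dihydroxy-6-[15-(2-methyl-1,3-dioxolan-2-yl)pentadecyl]benzoate | COC(=O)c1c(O)cc(O)cc1CCCCCCCCCCCCCCCC2(C)OCCO2 | intermediate
16 | 2,4-dihydroxy-6-[15-(2-methyl-1,3-dioxolan-2-yl)pentadecyl]benzoic acid | OC(=O)c1c(O)cc(O)cc1CCCCCCCCCCCCCCCC2(C)OCCO2 | intermediate (not isolated)
17 | 2,4-dihydroxy-6-(16-oxoheptadecyl)benzoic acid | CC(=O)CCCCCCCCCCCCCCCc1cc(O)cc(O)c1C(=O)O | intermediate (not isolated)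
18 | Hansfordiol B, 17-(3,5-dihydroxyphenyl)heptadecan-2-one | CC(=O)CCCCCCCCCCCCCCCc1cc(O)cc(O)c1 | target

**Step count.** Total: 9 steps. Longest linear sequence: 8 steps (steps 1, 2, 3, 4, 6, 7, 8, 9 from compound 1); step 5 is a one-step side branch.

**Steps most likely to fail**

Step 6 (dianion acylation). Proton transfer from the acidic 1,3-diketone product to unreacted dianion, sluggish addition of the poorly soluble long-chain amide at −78 °C, and acylation on oxygen could leave the coupling incomplete. The fallback sets out from 7 and returns at 11. The amide is reduced with i-Bu2AlH (THF, −78 °C) to 16-(2-methyl-1,3-dioxolan-2-yl)hexadecanal F1. The dianion of 10 (LiN(i-Pr)2, THF, −78 °C) adds to this far more electrophilic aldehyde in an aldol reaction to give 6-[4-hydroxy-19-(2-methyl-1,3-dioxolan-2-yl)-2-oxononadecyl]-2,2-dimethyl-4H-1,3-dioxin-4-one F2, whose alkoxide does not quench the dianion. Oxidation of the secondary alcohol with Dess–Martin periodinane (CH2Cl2, NaHCO3, rt) should then give 11.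

Step 8 (key step). Closure through the wrong atoms (Claisen attack on the ester, or lactonization to a pyrone, which is already possible at the acylketene stage of step 7), stalling at the hydrated ring before dehydration, or cleavage of the dioxolane during acidification could erode the step. The fallback sets out from 11 and returns at 16. The open-chain ester is bypassed: 11 is treated with Et3N in CH2Cl2 at rt (Cs2CO3 in MeOH if slow), so that C5 of the intact dioxinone, the same carbon as C2 of 13, adds to the same ketone. The ring should aromatize to 7-hydroxy-2,2-dimethyl-5-[15-(2-methyl-1,3-dioxolan-2-yl)pentadecyl]-4H-1,3-benzodioxin-4-one F3. No acylketene is formed, so neither the ketene-derived pyrone nor an ester Claisen closure is available. Hot aqueous KOH as in step 9 opens F3 with loss of acetone to the salt of acid 16, where the route is rejoined.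

Step 9 (saponification and decarboxylation). Acyl substitution at the resorcylate ester is slow because the carbonyl is flanked by two ortho substituents and is deactivated once the phenols are ionized, and long heating in alkali exposes the electron-rich ring to air oxidation. The fallback sets out from 11 and returns at 16. The thermolysis of step 7 is run with benzyl alcohol in place of methanol to give benzyl 22-(2-methyl-1,3-dioxolan-2-yl)-3,5,7-trioxodocosanoate F4 (again through acylketene 12). This is cyclized and aromatized with K2CO3 in i-PrOH/CH2Cl2 (no methanol, to avoid transesterification) and then AcOH to benzyl 2,4-dihydroxy-6-[15-(2-methyl-1,3-dioxolan-2-yl)pentadecyl]benzoate F5. Hydrogenolysis (H2, palladium on carbon (Pd/C), EtOAc, rt) removes the benzyl group as toluene under neutral conditions and should give acid 16, which is carried through the acidic half of step 9.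

**Further compounds**
F1 | step 6 | 16-(2-methyl-1,3-dioxolan-2-yl)hexadecanal | CC1(OCCO1)CCCCCCCCCCCCCCCC=O
F2 | step 6 | 6-[4-hydroxy-19-(2-methyl-1,3-dioxolan-2-yl)-2-oxononadecyl]-2,2-dimethyl-4H-1,3-dioxin-4-one (racemic) | CC1(OCCO1)CCCCCCCCCCCCCCCC(O)CC(=O)CC2=CC(=O)OC(C)(C)O2
F3 | step 8 | 7-hydroxy-2,2-dimethyl-5-[15-(2-methyl-1,3-dioxolan-2-yl)pentadecyl]-4H-1,3-benzodioxin-4-one | CC1(C)OC(=O)c2c(O1)cc(O)cc2CCCCCCCCCCCCCCCC3(C)OCCO3
F4 | step 9 | benzyl 22-(2-methyl-1,3-dioxolan-2-yl)-3,5,7-trioxodocosanoate | O=C(OCc1ccccc1)CC(=O)CC(=O)CC(=O)CCCCCCCCCCCCCCCC2(C)OCCO2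
F5 | step 9 | benzyl 2,4-dihydroxy-6-[15-(2-methyl-1,3-dioxolan-2-yl)pentadecyl]benzoate | O=C(OCc1ccccc1)c2c(O)cc(O)cc2CCCCCCCCCCCCCCCC3(C)OCCO3
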